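**Remarks on the chemistry (assumptions)**

- The target is the 3R ketone. The key-step alcohol 12 has the same spatial arrangement but is S, because its CH2OH arm ranks below the aryloxymethyl arm until it is oxidised. The structures of the key-step precursors and product were checked and needed no correction.
- The sense of induction of the phosphoric acid in step 7 cannot be predicted with confidence. The enantiomer of STRIP that favours the S alcohol is to be used.
- Design changes: the ring B methyl ether is removed with a thiolate, not a boron halide, to spare the chromene. The aryl–oxetane bond is made directly from the bromide, because a boronic acid coupling in hot alkoxide would strip the phenolic silyl ether; this also saves a step.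
- Compounds 1, 2, 8 and 10 are taken as commercial.

## Structural features

The target is a 3-arylchroman-4-one (isoflavanone). Ring A carries 5-OMe and 7-OH and is fused to the pyranone ring C (O1, C2, C3, C4=O). C3 carries ring B, which is fused to a 2,2-dimethylpyran (ring D) to give a 2H-chromene that is attached through its C6 and bears an 8-OH. C3 (R) is the only stereocentre, so it has no stereogenic neighbour and must be set by absolute control. It is tertiary, benzylic and alpha to the C4 ketone, so base, and more slowly acid, epimerises it; base can also open ring C by retro-oxa-Michael reaction. The chromene double bond is an electron-rich styrene that is sensitive to strong acid, hydrogenation and electrophilic oxidants. The 5-OMe must survive while two other phenols are unmasked, which rules out late Lewis-acid demethylation. The real difficulties are setting C3 where it cannot racemise and closing ring C onto the correct carbon of ring A (C4a, not C8). The key step uses the fact that C3 carries two one-carbon arms, C2 (bound to O1) and C4. With C4 at the alcohol level, C2–C3–C4 map onto a prochiral 3-aryloxetane whose two C–O bonds are enantiotopic.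

## Logic of the disconnections

**17 to 16.** The two O–Si bonds at the ring A C7 oxygen and the ring B C8 oxygen are cut. Free phenols would interfere with the nickel coupling, the acid catalysis, the oxidation and the acylation. There is no skeletal gain, but every earlier step becomes compatible. The forward step must unmask both phenols without base.

**16 to 14 (through 15).** The C4–C4a aryl ketone bond is cut. It lies ortho to the ether oxygen of a phloroglucinol-type ring, the classical position for Friedel–Crafts acylation. Ring C disappears and C3 sits in an open chain. The forward step must attack C4a rather than C8 and must be mild enough for the chromene and for C3.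

**14 to 12.** Only the oxidation level of the future C4 changes; no skeletal bond is cut. This allows the stereocentre to be made with no carbonyl beside it. The forward oxidation passes through 13, which must not lose configuration or eliminate the aryloxide.

**12 to 9 and 11.** The O1–C2 bond is cut. Both halves are achiral and of similar size, and the stereocentre arises from the choice between two enantiotopic C–O bonds of 9. The forward step demands catalyst control of that choice and O- rather than C-alkylation of 11.

**9 to 7 and 8.** The bond between oxetane C3 and the ring B carbon para to the pyran oxygen is cut. This C(sp2)–C(sp3) bond joins a commercial four-membered ring to an aryl bromide, so the oxetane need not be built. The forward coupling must work on an electron-rich bromide and without strong base.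

**7 to 6 to 5.** The O–Si bond and then the O–CH3 bond are exchanged. A methyl ether on ring B could not be removed at the end without endangering the 5-OMe, so the exchange is done early, when only a bromide and the chromene are present. The demethylation must leave the chromene intact.

**5 to 3 (through 4) to 1 and 2.** The ring D C4–C4a bond and the aryl O–C(CH3)2 bond are cut. Both come from one aryl propargyl ether by Claisen rearrangement and cyclisation. The regiochemistry is fixed because one ortho position of 1 carries OMe. This reaches two commercial compounds.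

**11 to 10.** One O–Si bond is cut. The forward step is monoprotection of a symmetric diol, and the bulky silyl group is chosen to steer steps 7 and 9.

## Other disconnections considered

**Alternative 1:** The cut is C3–C4, with closure of ring C. The racemic benzylic chloride/aroyl chloride A1 would be cyclised by NiCl2·glyme, a chiral bis(oxazoline) and Mn powder (or a cathode) to the bis-silyl isoflavanone A2.
- *In favour:* enantioconvergent nickel reductive coupling of acid chlorides with secondary benzylic chlorides is an established intermolecular route to alpha-aryl ketones, it needs no base, and it starts from a racemate. The acyl carbon is already on ring A, so the C4a/C8 question does not arise; on this point the alternative is better than the chosen plan.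
- *Against:* a six-ring intramolecular version has not been shown. A1 combines a para-alkoxybenzylic chloride that ionises readily with a doubly ortho-substituted aroyl chloride that must be made in its presence. The benzylnickel intermediate carries a beta-aryloxy group and could expel it. The hindered acylnickel species could lose CO.
- *Comparison:* on structure, both plans form C3 without base, but here it is formed already flanked by the ketone, whereas the chosen plan forms it with no carbonyl next to it. On mechanism, a radical/nickel pathway stands against polar hydrogen-bond catalysis, and both need new method development. On step economy, the two are about equal, or the alternative is slightly longer because A1 needs a regiodefined salicylate-type ring A block.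

**Alternative 2:** The cut is C3–C1', with no ring closure. Racemic bromoketone A3 and the arylzinc iodide A4 (from 7 by bromine–lithium exchange and ZnI2) would couple under NiCl2·glyme and a chiral pybox ligand near −30 °C to give A5, which is identical with 16.
- *In favour:* this is the most convergent plan. The stereocentre would be set in the last C–C bond formation, cold and base-free, under conditions designed for racemisable alpha-aryl ketones. It saves about two steps, so on step economy it is better than the chosen plan.
- *Against:* the reaction type is established for open-chain alpha-bromoketones. A cyclic bromoketone with a beta-aryloxy group has not been shown, and the alpha-keto radical or nickel enolate could expel the aryloxide and open ring C. A cyclic substrate may also fit the ligand pocket poorly.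
- *Comparison:* on structure, A3 needs the same regioselective closure onto ring A as the chosen plan, so the two are equal there. On mechanism, stereoconvergent radical capture at nickel stands against enantiotopic-group selection by a Brønsted acid; neither is precedented on its exact substrate. The chosen plan keeps C3 free of a flanking carbonyl for two further steps.

**Alternative 3:** No skeletal bond is cut at the key step. Racemic A6 would be reduced with the hand of RuCl(p-cymene)(TsDPEN) that leads to the 3R series, in HCO2H–Et3N, while C3 epimerises through the enol, to give the cis-(3R,4R)-chromanol A7. Oxidation of A7 would then give 16.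
- *In favour:* dynamic kinetic transfer hydrogenation is an established reaction type for 3-arylchroman-4-ones, so the key step needs no new method; on precedent it is better than the chosen plan. A6 is reachable by standard racemic chemistry with ring A regiochemistry fixed early.
- *Against:* the target is the ketone, so a reduction and a re-oxidation are added, and C3 is again alpha to the carbonyl after oxidation. The 5-OMe peri to C4 may slow hydride delivery. The 4-hydroxyl of A7 is a doubly oxygen-activated benzylic alcohol that could ionise and eliminate in formic acid.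
- *Comparison:* on structure, the alternative makes two stereocentres and destroys one, whereas the chosen plan makes one. On mechanism, metal–ligand bifunctional hydride transfer with substrate epimerisation stands against strain-release desymmetrisation. On step economy, the alternative is equal or slightly longer, but each step is precedented.

Key step: step 7

## Route

Step 1
Reactants: 1 4-bromo-2-methoxyphenol; 2 3-chloro-3-methylbut-1-yne
Product: 3 4-bromo-2-methoxy-1-[(2-methylbut-3-yn-2-yl)oxy]benzene
Conditions: K2CO3, KI (cat.), CuI (cat.), acetone, 56 °C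
Reagents that add atoms: none
Why: Copper-assisted O-alkylation of the phenoxide by the tertiary propargylic chloride (propargylic Williamson etherification) is the standard entry to aryl 1,1-dimethylpropargyl ethers; the aryl bromide and the methyl ether are inert.

Step 2
Reactants: 3 4-bromo-2-methoxy-1-[(2-methylbut-3-yn-2-yl)oxy]benzene
Product: 5 6-bromo-8-methoxy-2,2-dimethyl-2H-chromene, via allenylphenol 4 (not isolated)
Conditions: o-xylene, 140 °C
Reagents that add atoms: none
Why: Aromatic propargyl Claisen rearrangement: the [3,3] shift can go only to the one free ortho carbon (the other carries OMe) and enolisation gives 4, which closes ring D by 1,5-hydrogen shift and oxa-6π electrocyclisation.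

Step 3
Reactants: 5 6-bromo-8-methoxy-2,2-dimethyl-2H-chromene
Product: 6 6-bromo-2,2-dimethyl-2H-chromen-8-ol
Conditions: NaSEt, DMF, 120 °C; then 1 M HCl, 0 °C
Reagents that add atoms: none
Why: SN2 demethylation by a soft thiolate at the methyl carbon of a guaiacol-type ether; a nucleophilic reagent is chosen because BBr3-type Lewis acids would open or hydrobrominate the chromene, and the unactivated aryl bromide should not undergo substitution.

Step 4
Reactants: 6 6-bromo-2,2-dimethyl-2H-chromen-8-ol
Product: 7 [(6-bromo-2,2-dimethyl-2H-chromen-8-yl)oxy](tert-butyl)dimethylsilane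
Conditions: TBSCl, imidazole, DMF, 25 °C
Reagents that add atoms: tert-butyldimethylsilyl chloride, CC(C)(C)[Si](C)(C)Cl
Why: Standard imidazole-mediated silylation of a phenol; the silyl ether masks the acidic O–H for the nickel step and the acid-catalysed key step and is removed by fluoride at the end.

Step 5
Reactants: 7 [(6-bromo-2,2-dimethyl-2H-chromen-8-yl)oxy](tert-butyl)dimethylsilane; 8 3-iodooxetane
Product: 9 tert-butyl{[2,2-dimethyl-6-(oxetan-3-yl)-2H-chromen-8-yl]oxy}dimethylsilane
Conditions: NiI2 (10 mol%), 4,4'-di-tert-butyl-2,2'-bipyridine (10 mol%), Zn dust, pyridine (cat.), DMA, 60 °C, 8 added slowly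
Reagents that add atoms: none
Why: Nickel-catalysed reductive cross-electrophile coupling: the aryl bromide adds to zerovalent nickel, the oxetan-3-yl radical from the iodide is captured, and reductive elimination forms the C(sp2)–C(sp3) bond while Zn turns the catalyst over; no strong base is present, so the phenolic silyl ether should survive.

Step 6
Reactants: 10 5-methoxyresorcinol
Product: 11 3-methoxy-5-[(triisopropylsilyl)oxy]phenol
Conditions: TIPSCl (1 equiv), imidazole, DMF, 0 °C, 10 in excess (3 equiv)
Reagents that add atoms: triisopropylsilyl chloride, CC(C)[Si](Cl)(C(C)C)C(C)C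
Why: Statistical monosilylation of a symmetric diol, biased toward the mono ether by an excess of water-soluble 10; the bulky silyl group is chosen to shield its two ortho carbons in steps 7 and 9.

Step 7
Reactants: 9 tert-butyl{[2,2-dimethyl-6-(oxetan-3-yl)-2H-chromen-8-yl]oxy}dimethylsilane; 11 3-methoxy-5-[(triisopropylsilyl)oxy]phenol
Product: 12 (S)-2-[8-(tert-butyldimethylsilyloxy)-2,2-dimethyl-2H-chromen-6-yl]-3-[3-methoxy-5-(triisopropylsilyloxy)phenoxy]propan-1-ol
Conditions: STRIP (spirobiindane-derived chiral phosphoric acid with 2,4,6-triisopropylphenyl groups, 10 mol%, enantiomer chosen for (S)-12), 11 (2 equiv), toluene, 25–40 °C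
Reagents that add atoms: none
Why: Proposed new method: the phosphoric acid O–H hydrogen-bonds (at the limit protonates) the oxetane oxygen of 9 while its P=O oxygen accepts the O–H of 11, so the phenol oxygen is delivered in an SN2 sense to one of the two enantiotopic CH2 groups and the strain of the four-membered ring (about 106 kJ/mol) is released. The closest known reaction type is the chiral phosphoric acid-catalysed desymmetrising opening of 3-substituted oxetanes by thiols, by chloride and by tethered oxygen or nitrogen nucleophiles; an intermolecular phenol oxygen has not been used in this way. No ring is closed; only the O1–C2 bond is made. The one new stereocentre (the future C3) is controlled by the catalyst alone, which decides which C–O bond breaks; no bond at that carbon is made or broken and no carbonyl flanks it, so it cannot epimerise here. The step needs O- over C-alkylation, which the hydrogen-bonded delivery of the O–H, the non-polar solvent and the triisopropylsilyl group shielding two of the three nucleophilic ring carbons of 11 should favour. It also needs 11 to outcompete the alcohol of 12 as nucleophile, which the higher acidity of the phenol and its excess should secure. The acid is too weak to add to the chromene double bond or to cleave the silyl ethers.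

Step 8
Reactants: 12 (S)-2-[8-(tert-butyldimethylsilyloxy)-2,2-dimethyl-2H-chromen-6-yl]-3-[3-methoxy-5-(triisopropylsilyloxy)phenoxy]propan-1-ol
Product: 14 (R)-2-[8-(tert-butyldimethylsilyloxy)-2,2-dimethyl-2H-chromen-6-yl]-3-[3-methoxy-5-(triisopropylsilyloxy)phenoxy]propanoic acid, via aldehyde 13 (not isolated)
Conditions: TEMPO (20 mol%), PhI(OAc)2 (2.2 equiv), CH2Cl2–H2O, 0 → 25 °C
Reagents that add atoms: water, O
Why: Oxoammonium (TEMPO) oxidation with PhI(OAc)2 as terminal oxidant takes the alcohol to aldehyde 13, whose hydrate is oxidised on to the acid in the same flask; the medium is weakly acidic and chlorine-free, which should keep the enolisable beta-aryloxy aldehyde from epimerising or eliminating and spare the electron-rich rings and the chromene.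

Step 9
Reactants: 14 (R)-2-[8-(tert-butyldimethylsilyloxy)-2,2-dimethyl-2H-chromen-6-yl]-3-[3-methoxy-5-(triisopropylsilyloxy)phenoxy]propanoic acid
Product: 16 (R)-3-[8-(tert-butyldimethylsilyloxy)-2,2-dimethyl-2H-chromen-6-yl]-5-methoxy-7-(triisopropylsilyloxy)chroman-4-one, via mixed anhydride 15 (not isolated)
Conditions: (CF3CO)2O (1.5 equiv), CH2Cl2, 0 °C, short reaction time; cold aq. NaHCO3 quench
Reagents that add atoms: trifluoroacetic anhydride, O=C(OC(=O)C(F)(F)F)C(F)(F)F (adds the trifluoroacetyl group to intermediate 15 only; nothing from it remains in 16)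
Why: Intramolecular Friedel–Crafts acylation through mixed anhydride 15 closes the six-membered ring C onto a phloroglucinol-type ring without a Lewis acid; attack is expected at C4a, between O1 and OMe, because the carbon on the other side of O1 is shielded by the triisopropylsilyloxy group, and without base no ketene forms, so C3 should keep its configuration.

Step 10
Reactants: 16 (R)-3-[8-(tert-butyldimethylsilyloxy)-2,2-dimethyl-2H-chromen-6-yl]-5-methoxy-7-(triisopropylsilyloxy)chroman-4-one
Product: 17 (R)-7-hydroxy-3-(8-hydroxy-2,2-dimethyl-2H-chromen-6-yl)-5-methoxychroman-4-one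
Conditions: HF·pyridine, pyridine, THF, 0 → 25 °C
Reagents that add atoms: none
Why: Fluoride cleavage of both aryl silyl ethers under buffered, weakly acidic conditions; basic fluoride is avoided because phenoxide formation would epimerise C3 or open ring C by retro-oxa-Michael reaction, and the pyridine buffer keeps HF from adding to the chromene.

## Compound list

1 | 4-bromo-2-methoxyphenol | COc1cc(Br)ccc1O | starting material
2 | 3-chloro-3-methylbut-1-yne | CC(C)(Cl)C#C | starting material
3 | 4-bromo-2-methoxy-1-[(2-methylbut-3-yn-2-yl)oxy]benzene | COc1cc(Br)ccc1OC(C)(C)C#C | intermediate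
4 | 4-bromo-2-methoxy-6-(3-methylbuta-1,2-dien-1-yl)phenol | COc1cc(Br)cc(C=C=C(C)C)c1O | intermediate (not isolated)
5 | 6-bromo-8-methoxy-2,2-dimethyl-2H-chromene | COc1cc(Br)cc2c1OC(C)(C)C=C2 | intermediate
6 | 6-bromo-2,2-dimethyl-2H-chromen-8-ol | Oc1cc(Br)cc2c1OC(C)(C)C=C2 | intermediate
7 | [(6-bromo-2,2-dimethyl-2H-chromen-8-yl)oxy](tert-butyl)dimethylsilane | CC(C)(C)[Si](C)(C)Oc1cc(Br)cc2c1OC(C)(C)C=C2 | intermediate
8 | 3-iodooxetane | IC1COC1 | starting material
9 | tert-butyl{[2,2-dimethyl-6-(oxetan-3-yl)-2H-chromen-8-yl]oxy}dimethylsilane | C1OCC1c1cc(O[Si](C)(C)C(C)(C)C)c2c(c1)C=CC(C)(C)O2 | intermediate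
10 | 5-methoxyresorcinol | COc1cc(O)cc(O)c1 | starting material
11 | 3-methoxy-5-[(triisopropylsilyl)oxy]phenol | COc1cc(O)cc(O[Si](C(C)C)(C(C)C)C(C)C)c1 | intermediate
12 | (S)-2-[8-(tert-butyldimethylsilyloxy)-2,2-dimethyl-2H-chromen-6-yl]-3-[3-methoxy-5-(triisopropylsilyloxy)phenoxy]propan-1-ol | OC[C@H](c1cc(O[Si](C)(C)C(C)(C)C)c2c(c1)C=CC(C)(C)O2)COc1cc(OC)cc(O[Si](C(C)C)(C(C)C)C(C)C)c1 | intermediate
13 | (R)-2-[8-(tert-butyldimethylsilyloxy)-2,2-dimethyl-2H-chromen-6-yl]-3-[3-methoxy-5-(triisopropylsilyloxy)phenoxy]propanal | O=C[C@H](c1cc(O[Si](C)(C)C(C)(C)C)c2c(c1)C=CC(C)(C)O2)COc1cc(OC)cc(O[Si](C(C)C)(C(C)C)C(C)C)c1 | intermediate (not isolated)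
14 | (R)-2-[8-(tert-butyldimethylsilyloxy)-2,2-dimethyl-2H-chromen-6-yl]-3-[3-methoxy-5-(triisopropylsilyloxy)phenoxy]propanoic acid | OC(=O)[C@H](c1cc(O[Si](C)(C)C(C)(C)C)c2c(c1)C=CC(C)(C)O2)COc1cc(OC)cc(O[Si](C(C)C)(C(C)C)C(C)C)c1 | intermediate
15 | (R)-2-[8-(tert-butyldimethylsilyloxy)-2,2-dimethyl-2H-chromen-6-yl]-3-[3-methoxy-5-(triisopropylsilyloxy)phenoxy]propanoic trifluoroacetic anhydride | O=C(OC(=O)C(F)(F)F)[C@H](c1cc(O[Si](C)(C)C(C)(C)C)c2c(c1)C=CC(C)(C)O2)COc1cc(OC)cc(O[Si](C(C)C)(C(C)C)C(C)C)c1 | intermediate (not isolated)
16 | (R)-3-[8-(tert-butyldimethylsilyloxy)-2,2-dimethyl-2H-chromen-6-yl]-5-methoxy-7-(triisopropylsilyloxy)chroman-4-one | COc1cc(O[Si](C(C)C)(C(C)C)C(C)C)cc2c1C(=O)[C@H](c1cc(O[Si](C)(C)C(C)(C)C)c3c(c1)C=CC(C)(C)O3)CO2 | intermediate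
17 | (R)-7-hydroxy-3-(8-hydroxy-2,2-dimethyl-2H-chromen-6-yl)-5-methoxychroman-4-one | COc1cc(O)cc2c1C(=O)[C@H](c1cc(O)c3c(c1)C=CC(C)(C)O3)CO2 | target

## Step count and least certain steps

Total: 10 steps. Longest linear sequence: 9 steps (from 1 through steps 1–5 and 7–10); step 6 is a one-step side branch.

**Step 7 (key step, proposed new method).**
- *What may go wrong:* Friedel–Crafts C-alkylation at the ring carbons of 11 in place of O-alkylation; slow opening, because a neutral phenol is a weaker partner for the acid than a thiol or chloride; chain growth when the alcohol just formed opens a second oxetane; poor discrimination between the two enantiotopic C–O bonds.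
- *Fallback (known chemistry), from 9 back to 12:* the oxetane would be desymmetrised with bromide, using TMSBr and a chiral squaramide hydrogen-bond donor at low temperature, an established enantioselective oxetane opening. This would give (S)-{3-bromo-2-[8-(tert-butyldimethylsilyloxy)-2,2-dimethyl-2H-chromen-6-yl]propoxy}trimethylsilane F1. SN2 displacement of the primary bromide by the potassium salt of 11 (K2CO3, MeCN, 40 °C) would give the trimethylsilyl ether of 12, (R)-{2-[8-(tert-butyldimethylsilyloxy)-2,2-dimethyl-2H-chromen-6-yl]-3-[3-methoxy-5-(triisopropylsilyloxy)phenoxy]propoxy}trimethylsilane F2. A citric acid work-up would release 12. The C–O bond is then made in a separate substitution step and the stereocentre is set by a known halide opening.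

**Step 9.**
- *What may go wrong:* acylation at C8 instead of C4a if the steric bias of the silyl group is too small; acid-promoted hydration or oligomerisation of the chromene; trifluoroacetylation of the chromene olefin; acid-catalysed enolisation with loss of configuration at C3.
- *Fallback, from 12 back to 16 (replaces steps 8 and 9):* directed ortho-lithiation of 12 (n-BuLi, 2.2 equiv, THF, 0 °C) should occur between the two alkoxy groups of ring A, because the silyloxy group neither directs nor admits the base. An I2 quench would give (S)-2-[8-(tert-butyldimethylsilyloxy)-2,2-dimethyl-2H-chromen-6-yl]-3-[2-iodo-3-methoxy-5-(triisopropylsilyloxy)phenoxy]propan-1-ol F3. Dess–Martin oxidation (NaHCO3, CH2Cl2) would give (R)-2-[8-(tert-butyldimethylsilyloxy)-2,2-dimethyl-2H-chromen-6-yl]-3-[2-iodo-3-methoxy-5-(triisopropylsilyloxy)phenoxy]propanal F4, to be used at once. Intramolecular Nozaki–Hiyama–Kishi addition (CrCl2, NiCl2 cat., DMF, 25 °C) would give (3R)-3-[8-(tert-butyldimethylsilyloxy)-2,2-dimethyl-2H-chromen-6-yl]-5-methoxy-7-(triisopropylsilyloxy)chroman-4-ol F5 as a mixture at C4. A second Dess–Martin oxidation would give 16. The regiochemistry is then fixed by the position of the iodine and no strong acid is used.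

**Step 5.**
- *What may go wrong:* homocoupling or reduction of the reactive secondary iodide before the electron-rich aryl bromide has added to nickel; addition of the oxetanyl radical to the chromene double bond; zinc halide-promoted opening of the oxetane.
- *Fallback, from 7 back to 9:* the oxetane would be built instead of coupled. Pd-catalysed alpha-arylation of diethyl malonate with 7 (Pd(dba)2, P(t-Bu)3, K3PO4, toluene, 70 °C) would give diethyl 2-[8-(tert-butyldimethylsilyloxy)-2,2-dimethyl-2H-chromen-6-yl]malonate F6. Reduction (LiAlH4, THF, 0 °C) would give 2-[8-(tert-butyldimethylsilyloxy)-2,2-dimethyl-2H-chromen-6-yl]propane-1,3-diol F7. Treatment with n-BuLi and TsCl would form 2-[8-(tert-butyldimethylsilyloxy)-2,2-dimethyl-2H-chromen-6-yl]-3-hydroxypropyl 4-methylbenzenesulfonate F8 in the flask, and a second equivalent of n-BuLi (THF, 0 → 60 °C) would close it to 9 by intramolecular Williamson etherification.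

## Further compounds

F1 | step 7 | (S)-{3-bromo-2-[8-(tert-butyldimethylsilyloxy)-2,2-dimethyl-2H-chromen-6-yl]propoxy}trimethylsilane | C[Si](C)(C)OC[C@H](c1cc(O[Si](C)(C)C(C)(C)C)c2c(c1)C=CC(C)(C)O2)CBr
F2 | step 7 | (R)-{2-[8-(tert-butyldimethylsilyloxy)-2,2-dimethyl-2H-chromen-6-yl]-3-[3-methoxy-5-(triisopropylsilyloxy)phenoxy]propoxy}trimethylsilane | C[Si](C)(C)OC[C@H](c1cc(O[Si](C)(C)C(C)(C)C)c2c(c1)C=CC(C)(C)O2)COc1cc(OC)cc(O[Si](C(C)C)(C(C)C)C(C)C)c1
F3 | step 9 | (S)-2-[8-(tert-butyldimethylsilyloxy)-2,2-dimethyl-2H-chromen-6-yl]-3-[2-iodo-3-methoxy-5-(triisopropylsilyloxy)phenoxy]propan-1-ol | OC[C@H](c1cc(O[Si](C)(C)C(C)(C)C)c2c(c1)C=CC(C)(C)O2)COc1cc(O[Si](C(C)C)(C(C)C)C(C)C)cc(OC)c1I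
F4 | step 9 | (R)-2-[8-(tert-butyldimethylsilyloxy)-2,2-dimethyl-2H-chromen-6-yl]-3-[2-iodo-3-methoxy-5-(triisopropylsilyloxy)phenoxy]propanal | O=C[C@H](c1cc(O[Si](C)(C)C(C)(C)C)c2c(c1)C=CC(C)(C)O2)COc1cc(O[Si](C(C)C)(C(C)C)C(C)C)cc(OC)c1I
F5 | step 9 | (3R)-3-[8-(tert-butyldimethylsilyloxy)-2,2-dimethyl-2H-chromen-6-yl]-5-methoxy-7-(triisopropylsilyloxy)chroman-4-ol (both C4 epimers) | COc1cc(O[Si](C(C)C)(C(C)C)C(C)C)cc2c1C(O)[C@H](c1cc(O[Si](C)(C)C(C)(C)C)c3c(c1)C=CC(C)(C)O3)CO2
F6 | step 5 | diethyl 2-[8-(tert-butyldimethylsilyloxy)-2,2-dimethyl-2H-chromen-6-yl]malonate | CCOC(=O)C(C(=O)OCC)c1cc(O[Si](C)(C)C(C)(C)C)c2c(c1)C=CC(C)(C)O2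
F7 | step 5 | 2-[8-(tert-butyldimethylsilyloxy)-2,2-dimethyl-2H-chromen-6-yl]propane-1,3-diol | OCC(CO)c1cc(O[Si](C)(C)C(C)(C)C)c2c(c1)C=CC(C)(C)O2
F8 | step 5 | 2-[8-(tert-butyldimethylsilyloxy)-2,2-dimethyl-2H-chromen-6-yl]-3-hydroxypropyl 4-methylbenzenesulfonate (racemic) | Cc1ccc(cc1)S(=O)(=O)OCC(CO)c1cc(O[Si](C)(C)C(C)(C)C)c2c(c1)C=CC(C)(C)O2
A1 | alternative 1 | 2-{2-chloro-2-[2,2-dimethyl-8-(triisopropylsilyloxy)-2H-chromen-6-yl]ethoxy}-6-methoxy-4-(triisopropylsilyloxy)benzoyl chloride (racemic) | COc1cc(O[Si](C(C)C)(C(C)C)C(C)C)cc(OCC(Cl)c2cc(O[Si](C(C)C)(C(C)C)C(C)C)c3c(c2)C=CC(C)(C)O3)c1C(=O)Cl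
A2 | alternative 1 | (R)-3-[2,2-dimethyl-8-(triisopropylsilyloxy)-2H-chromen-6-yl]-5-methoxy-7-(triisopropylsilyloxy)chroman-4-one | COc1cc(O[Si](C(C)C)(C(C)C)C(C)C)cc2c1C(=O)[C@H](c1cc(O[Si](C(C)C)(C(C)C)C(C)C)c3c(c1)C=CC(C)(C)O3)CO2
A3 | alternative 2 | 3-bromo-5-methoxy-7-(triisopropylsilyloxy)chroman-4-one (racemic) | COc1cc(O[Si](C(C)C)(C(C)C)C(C)C)cc2c1C(=O)C(Br)CO2
A4 | alternative 2 | [8-(tert-butyldimethylsilyloxy)-2,2-dimethyl-2H-chromen-6-yl]zinc iodide | CC(C)(C)[Si](C)(C)Oc1cc([Zn]I)cc2c1OC(C)(C)C=C2
A5 | alternative 2 | (R)-3-[8-(tert-butyldimethylsilyloxy)-2,2-dimethyl-2H-chromen-6-yl]-5-methoxy-7-(triisopropylsilyloxy)chroman-4-one | COc1cc(O[Si](C(C)C)(C(C)C)C(C)C)cc2c1C(=O)[C@H](c1cc(O[Si](C)(C)C(C)(C)C)c3c(c1)C=CC(C)(C)O3)CO2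
A6 | alternative 3 | 3-[8-(tert-butyldimethylsilyloxy)-2,2-dimethyl-2H-chromen-6-yl]-5-methoxy-7-(triisopropylsilyloxy)chroman-4-one (racemic) | COc1cc(O[Si](C(C)C)(C(C)C)C(C)C)cc2c1C(=O)C(c1cc(O[Si](C)(C)C(C)(C)C)c3c(c1)C=CC(C)(C)O3)CO2
A7 | alternative 3 | cis-(3R,4R)-3-[8-(tert-butyldimethylsilyloxy)-2,2-dimethyl-2H-chromen-6-yl]-5-methoxy-7-(triisopropylsilyloxy)chroman-4-ol | COc1cc(O[Si](C(C)C)(C(C)C)C(C)C)cc2c1[C@H](O)[C@H](c1cc(O[Si](C)(C)C(C)(C)C)c3c(c1)C=CC(C)(C)O3)CO2
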